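## The problem

The target 17 is a monocyclic tetrahydrofuran, O1–C2–C3–C4–C5. C2 carries the 3,4,5-trimethoxyphenyl group (ring A), C3 a hydroxymethyl group and C4 the 2,4,5-trimethoxybenzyl group (CH2–ring B); C5 is an unsubstituted methylene. The three contiguous stereocentres are (2R,3R,4R) and put all three substituents on one face of the ring. This is the most crowded arrangement, so none of the centres may be set under equilibrating conditions. C2 is the natural anchor: it can be made by asymmetric catalysis at an aldehyde carbon, it can send a reagent to the opposite face at C3, and C2 and C3 together can send hydrogen to one face at C4. The fragile points are the benzylic C2–O1 bond (open to acid and to hydrogenolysis), the two electron-rich arenes (ring B above all, open to electrophiles and strong acids), and C3 while it is at the carboxyl level, where its hydrogen is acidic and epimerisation leads to the trans isomer. The enabling feature is that C3 bears a single carbon branch and lies between C2 and C4. Read as an ester, this is the pattern left when a six-membered α-diazoketone O1–C2–C(N2)–C(=O)–C=C contracts through a ketene. The five-membered ring, the C3–C4 bond and the C3 stereocentre can therefore all come from one rearrangement of a dihydropyranone that asymmetric hetero-Diels–Alder chemistry delivers directly.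

## Retrosynthesis

**17 ⇒ 16.** The C3 hydroxymethyl group is taken back to a methyl ester, giving the all-cis ester 16. No skeletal bond is cut. The ester is the group a ketene leaves behind, so this adjustment exposes the rearrangement. The forward reduction must be faster than enolisation at C3.

**16 ⇒ 15.** The C4–H and C5–H bonds are removed to give the 2,3-dihydrofuran 15, an enol ether with C4=C5. Taking out C4 as a stereocentre here is better than taking out C2 or C3, because in 15 the C2 aryl group and the C3 ester are cis and both shield the same face. Hydrogen must arrive from the other face, which is exactly what the all-cis target needs. The forward step must reduce a trisubstituted enol ether without migrating it, without epimerising C3 and without cleaving C2–O1.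

**15 ⇒ 12 (key disconnection).** The C3–C4 bond of the furan is cut and C4 is reattached to the ester carbon, which becomes a ring ketone. C3 becomes a diazo carbon. The result is the 3-diazo-2,3-dihydropyran-4-one 12. In the forward sense, loss of nitrogen with a 1,2-shift gives ketene 13, the alcohol solvent adds to give ester enol 14, and protonation gives 15.

- Against a direct five-ring cyclisation (O1–C2 or O1–C5 closure of an acyclic chain), this cut removes no stereocentre that must be rebuilt on an open chain.
- It turns the hard all-cis problem into one kinetic protonation next to an existing centre.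
- The precursor is simpler by one stereocentre, and its ring comes from a two-component cycloaddition.
- The forward reaction must make the vinyl carbon migrate (no other group can), add the alcohol to the ketene, and deliver the proton to C3 anti to ring A.

**12 ⇒ 10.** The diazo group is removed to the methylene ketone 10. The ketone has one enolisable α-carbon (C3 of the pyranone); the other α-carbon is sp2 and fully substituted. Diazo transfer through the trifluoroacetyl ketone 11 therefore has no regiochemical choice. The forward step must keep the enolate from ejecting O1, which would open the ring.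

**10 ⇒ 5 + 9.** The bond between C5 of the pyranone and the benzylic CH2 is cut, giving the α-iodoenone 5 and the benzylzinc chloride 9. Compound 9 is traced through chloride 8 and alcohol 7 to aldehyde 6. This sp2–sp3 coupling is preferred to carrying the benzyl group on the diene, which would need a bespoke diene for the asymmetric cycloaddition. It is done before diazo transfer because a diazo group does not tolerate palladium and organozinc reagents. The precursors are an iodide two steps from commercial material and a benzyl metal three operations from an aldehyde. The coupling must be neutral so that C2 is safe.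

**5 ⇒ 4.** The C5–I bond is removed to the parent dihydropyranone 4. C5 is the nucleophilic carbon of the enol ether, so electrophilic iodination is inherently selective for it.

**4 ⇒ 1 + 2.** The C2–C3 and O1–C6 bonds of the pyranone are cut to aldehyde 1 and silyloxydiene 2, passing through the aldol adduct 3. This is the only place where absolute configuration is introduced, and it uses a catalytic asymmetric reaction of an aromatic aldehyde. Both components are commercial.

## Roads not taken

**Alternative 1:** Prins–pinacol ring contraction.

- Cut: the target is cut at C4–C5 and C2–C3, with C5 coming from a formaldehyde acetal. The precursor is the cis-dioxolane A1, whose Z-alkene carries the CH2–ring B unit.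
- Forward key step: SnCl4 opens the acetal to the O1=C5H2 oxocarbenium ion, the alkene closes a six-membered chair (C4–C5), and the benzylic carbinol carbon shifts to C3 as the second oxygen becomes the formyl group. The product is the all-cis aldehyde A2.
- Merits: one step forms two C–C bonds and the ring. The chair transition state with the aryl group equatorial and the Z-substituent axial leads to the all-cis pattern. A2 is a single borohydride reduction from 17, so the endgame is one step shorter than in the chosen plan.
- Weak points: the alkene is 1,2-disubstituted, so the positive charge developing at C3 is secondary and unstabilised. The electron-rich ring B and the ring A benzylic C–O bond offer easier outlets for a strong Lewis acid. A1 needs a Z-alkene and two defined carbinol centres, which costs its own asymmetric step and a cis-selective semireduction. A2 carries a formyl group on the all-cis C3 and epimerises more readily than ester 16.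
- Comparison: this road is better in bond construction per step and in endgame length. The chosen plan sets against it a unimolecular rearrangement that does not depend on cation stability, neutral conditions toward both arenes, and a stereochemical entry made in one catalytic step.

**Alternative 2:** Allenol coupling–cyclisation.

- Cut: the C4–CH2 and O1–C5 bonds are cut, leading to the α-allenol A3 and benzyl chloride 8.
- Forward key step: zerovalent palladium (Pd(PPh3)4) inserts into 8, the benzyl group adds to the central allene carbon, and the hydroxyl group closes onto the CH2 terminus of the π-allyl complex. The product is the 2,5-dihydrofuran A4.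
- Merits: a short, convergent assembly in which the ring and the benzyl bond form together, and an overall sequence of about six steps, shorter than the chosen plan.
- Weak points: A4 has a tetrasubstituted C3=C4 alkene, and both C3 and C4 must then be set in one hydrogenation controlled only by C2. That alkene is hard to reduce, and C2–O1 in A4 is both allylic and benzylic, so hydrogenolysis is a real competitor. Attack of the hydroxyl group at the internal terminus (vinyl epoxide) competes with ring closure. A3 must be made enantioenriched by an asymmetric allenylation of aldehyde 1, which is less general than the cycloaddition used here.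
- Comparison: this road is better in step count. The chosen plan sets C3 and C4 in two separate, easier events (a protonation and the hydrogenation of a trisubstituted enol ether) and meets the tetrasubstituted alkene only in its fallback.

**Alternative 3:** Three-component oxa-Michael, carbopalladation and arylation.

- Cut: the O1–C2, C3–C4 and aryl–CH bonds are cut, leading to the benzylidenemalonate A5, the aryl iodide A6 and propargyl alcohol A7.
- Forward key step: the alkoxide of A7 adds to A5, the malonate anion attacks the alkyne activated by the arylpalladium iodide from A6 (5-exo-dig), and reductive elimination gives the Z-benzylidene diester A8. The palladium comes from PdCl2(PPh3)2 with a chiral bisphosphine.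
- Merits: all carbons of the target are assembled in one step from three simple pieces. It is the most convergent of the four plans and the shortest, at about five steps.
- Weak points: C2 is created in a reversible oxa-Michael addition remote from the metal, so the chiral ligand has no clear way to control it. C3 is quaternary in A8, and removing one ester sets it under conditions that favour the 2,3-trans isomer, the opposite of what is needed. The exocyclic alkene must then be reduced to set C4.
- Comparison: this road is better in convergence and length. The chosen plan has a dependable source of absolute configuration and a kinetic, substrate-controlled way to the cis C2/C3 relationship, which this road lacks.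

Key step: step 7

Assumption: the (R)-BINOL/Ti(OiPr)4 catalyst is taken to direct the diene to the Re face of aldehyde 1, as with simple aromatic aldehydes; if the sense is the reverse, (S)-BINOL is used and the route is otherwise unchanged.

## Route

Step 1
Reactants: 1 3,4,5-trimethoxybenzaldehyde; 2 (E)-1-methoxy-3-(trimethylsilyloxy)buta-1,3-diene
Product: 4 (R)-2-(3,4,5-trimethoxyphenyl)-2,3-dihydro-4H-pyran-4-one, via silyl aldol adduct 3 (not isolated)
Conditions: (R)-BINOL (20 mol%), Ti(OiPr)4 (10 mol%), 4 Å MS, Et2O, −20 °C; then CF3CO2H, CH2Cl2, 0 °C
Reagents that add atoms: none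
Why: Catalytic asymmetric hetero-Diels–Alder reaction in its stepwise Mukaiyama aldol form: the chiral titanium BINOLate activates aldehyde 1 and directs diene 2 to its Re face, and CF3CO2H then closes adduct 3 by oxa-Michael addition and loss of methanol, so the C2 stereocentre (R) is set by the catalyst.

Step 2
Reactants: 4 (R)-2-(3,4,5-trimethoxyphenyl)-2,3-dihydro-4H-pyran-4-one
Product: 5 (R)-5-iodo-2-(3,4,5-trimethoxyphenyl)-2,3-dihydro-4H-pyran-4-one
Conditions: I2, pyridine, CH2Cl2, 0 °C to rt
Reagents that add atoms: iodine, II
Why: α-Iodination of an enone by the iodine–pyridine addition–elimination sequence; C5 is the nucleophilic β-carbon of the enol ether, so substitution occurs there, and the mild electrophile leaves ring A and the C2 centre alone.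

Step 3
Reactants: 6 2,4,5-trimethoxybenzaldehyde
Product: 7 (2,4,5-trimethoxyphenyl)methanol
Conditions: NaBH4, MeOH, 0 °C
Reagents that add atoms: none
Why: Borohydride reduction of an aromatic aldehyde to the benzylic alcohol.

Step 4
Reactants: 7 (2,4,5-trimethoxyphenyl)methanol
Product: 8 1-(chloromethyl)-2,4,5-trimethoxybenzene
Conditions: SOCl2, pyridine, CH2Cl2, 0 °C; used at once without chromatography
Reagents that add atoms: thionyl chloride, O=S(Cl)Cl
Why: Chlorodehydroxylation of a benzylic alcohol with SOCl2; pyridine traps HCl so that the very electron-rich chloride does not alkylate itself in a Friedel–Crafts sense, and 8 is taken on immediately.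

Step 5
Reactants: 8 1-(chloromethyl)-2,4,5-trimethoxybenzene; 5 (R)-5-iodo-2-(3,4,5-trimethoxyphenyl)-2,3-dihydro-4H-pyran-4-one
Product: 10 (R)-5-(2,4,5-trimethoxybenzyl)-2-(3,4,5-trimethoxyphenyl)-2,3-dihydro-4H-pyran-4-one, via benzylzinc chloride 9 (not isolated)
Conditions: Zn dust, LiCl, THF, 25 °C; then 5, Pd(OAc)2 (2 mol%), SPhos (4 mol%), THF, 25 °C
Reagents that add atoms: none
Why: LiCl-assisted insertion of zinc into the benzylic C–Cl bond gives 9, and Negishi coupling of benzylzinc halides with α-iodoenones is established; the neutral, room-temperature conditions leave the ketone, its α-hydrogens and the C2 centre untouched.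

Step 6
Reactants: 10 (R)-5-(2,4,5-trimethoxybenzyl)-2-(3,4,5-trimethoxyphenyl)-2,3-dihydro-4H-pyran-4-one
Product: 12 (S)-3-diazo-5-(2,4,5-trimethoxybenzyl)-2-(3,4,5-trimethoxyphenyl)-2,3-dihydro-4H-pyran-4-one, via trifluoroacetyl ketone 11 (not isolated)
Conditions: LiN(SiMe3)2, THF, −78 °C; CF3CO2CH2CF3, −78 °C; then MeSO2N3, Et3N, H2O, MeCN, 25 °C
Reagents that add atoms: methanesulfonyl azide, CS(=O)(=O)N=[N+]=[N-]
Why: Detrifluoroacetylative diazo transfer (a Regitz-type transfer to an activated ketone): kinetic enolisation is possible only at C3 because the other α-carbon is sp2 and fully substituted, Claisen trifluoroacetylation gives 11, and the sulfonyl azide transfers N2 with cleavage of the trifluoroacetyl group. The low temperature of the enolate stage is meant to keep the enolate from ejecting O1. C2 is untouched; its descriptor changes from R to S only because the diazo carbon now outranks ring A.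

Step 7
Reactants: 12 (S)-3-diazo-5-(2,4,5-trimethoxybenzyl)-2-(3,4,5-trimethoxyphenyl)-2,3-dihydro-4H-pyran-4-one
Product: 15 methyl (2R,3S)-4-(2,4,5-trimethoxybenzyl)-2-(3,4,5-trimethoxyphenyl)-2,3-dihydrofuran-3-carboxylate, via ring-contracted ketene 13 (not isolated), via ester enol 14 (not isolated)
Conditions: hν (λ > 300 nm, borosilicate filter), degassed MeOH, 0 °C; crude product taken directly into step 8
Reagents that add atoms: methanol, CO
Why: Excitation of the cyclic diazoketone 12, which is locked in the s-Z geometry, expels N2 with a concerted 1,2-shift of the sp2 carbon C5 of the pyranone from the carbonyl carbon to the diazo carbon (Wolff rearrangement), so that free-carbene pathways such as a 1,2-hydride shift from C2–H or O–H insertion should stay minor. The five-membered ring is closed by ring contraction: the new C3–C4 bond of the dihydrofuran comes from the migration, not from an exo or endo cyclisation, and the former carbonyl carbon is pushed out of the ring as the ketene 13. Methanol adds to 13 to give the ester enol 14, which is protonated at C3, the α-carbon and usual kinetic site of a dienol, and not at C5, so the enol ether is kept. The new stereocentre C3 is controlled by the resident C2 centre: the proton reaches the nearly planar ring on the face opposite ring A, which places the ester cis to ring A. The closest known reaction type is the photochemical Wolff ring contraction of cyclic α-diazoketones in alcohols, established for 3-diazochroman-4-ones and for diazonaphthoquinones, where an sp2 carbon migrates as here. The selectivity needed is regiochemical, secured because the only migrating candidate on the carbonyl carbon is C5, and facial, secured by the C2 aryl group; C2 takes part in no bond change and keeps its configuration, its descriptor returning to R only through the priority change at C3. Neutral conditions, low temperature and direct use of crude 15 are meant to prevent epimerisation of the doubly activated C3–H.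

Step 8
Reactants: 15 methyl (2R,3S)-4-(2,4,5-trimethoxybenzyl)-2-(3,4,5-trimethoxyphenyl)-2,3-dihydrofuran-3-carboxylate
Product: 16 methyl (2R,3S,4R)-4-(2,4,5-trimethoxybenzyl)-2-(3,4,5-trimethoxyphenyl)tetrahydrofuran-3-carboxylate
Conditions: H2 (1 atm), Rh/Al2O3 (5 wt%), EtOAc, 25 °C
Reagents that add atoms: none
Why: Heterogeneous syn hydrogenation of the trisubstituted enol ether; the C3 ester and ring A at C2 block the same face, so hydrogen adds to C4 from the other face and the benzyl group ends cis to both, setting C4 (R). Rhodium is chosen over palladium because it is less given to alkene migration and to hydrogenolysis of the benzylic C2–O1 bond.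

Step 9
Reactants: 16 methyl (2R,3S,4R)-4-(2,4,5-trimethoxybenzyl)-2-(3,4,5-trimethoxyphenyl)tetrahydrofuran-3-carboxylate
Product: 17 [(2R,3R,4R)-4-(2,4,5-trimethoxybenzyl)-2-(3,4,5-trimethoxyphenyl)tetrahydrofuran-3-yl]methanol
Conditions: LiAlH4, THF, −20 to 0 °C
Reagents that add atoms: none
Why: Hydride reduction of the ester to the primary alcohol; at low temperature reduction is faster than enolisation, so the all-cis C3 centre is carried through (its descriptor becomes R by priority change only), and no other group in 16 reacts with LiAlH4.

## Compound list

1 | 3,4,5-trimethoxybenzaldehyde | COc1cc(C=O)cc(OC)c1OC | starting material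
2 | (E)-1-methoxy-3-(trimethylsilyloxy)buta-1,3-diene | CO/C=C/C(=C)O[Si](C)(C)C | starting material
3 | (R,E)-1-methoxy-5-(3,4,5-trimethoxyphenyl)-5-(trimethylsilyloxy)pent-1-en-3-one | CO/C=C/C(=O)C[C@@H](O[Si](C)(C)C)c1cc(OC)c(OC)c(OC)c1 | intermediate
4 | (R)-2-(3,4,5-trimethoxyphenyl)-2,3-dihydro-4H-pyran-4-one | O=C1C=CO[C@@H](c2cc(OC)c(OC)c(OC)c2)C1 | intermediate
5 | (R)-5-iodo-2-(3,4,5-trimethoxyphenyl)-2,3-dihydro-4H-pyran-4-one | O=C1C(I)=CO[C@@H](c2cc(OC)c(OC)c(OC)c2)C1 | intermediate
6 | 2,4,5-trimethoxybenzaldehyde | COc1cc(OC)c(C=O)cc1OC | starting material
7 | (2,4,5-trimethoxyphenyl)methanol | COc1cc(OC)c(CO)cc1OC | intermediate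
8 | 1-(chloromethyl)-2,4,5-trimethoxybenzene | COc1cc(OC)c(CCl)cc1OC | intermediate
9 | (2,4,5-trimethoxybenzyl)zinc chloride | COc1cc(OC)c(C[Zn]Cl)cc1OC | intermediate
10 | (R)-5-(2,4,5-trimethoxybenzyl)-2-(3,4,5-trimethoxyphenyl)-2,3-dihydro-4H-pyran-4-one | COc1cc(OC)c(OC)cc1CC1=CO[C@@H](c2cc(OC)c(OC)c(OC)c2)CC1=O | intermediate
11 | (2R)-3-(trifluoroacetyl)-5-(2,4,5-trimethoxybenzyl)-2-(3,4,5-trimethoxyphenyl)-2,3-dihydro-4H-pyran-4-one (C3 not defined, largely enolised) | COc1cc(OC)c(OC)cc1CC1=CO[C@@H](c2cc(OC)c(OC)c(OC)c2)C(C(=O)C(F)(F)F)C1=O | intermediate
12 | (S)-3-diazo-5-(2,4,5-trimethoxybenzyl)-2-(3,4,5-trimethoxyphenyl)-2,3-dihydro-4H-pyran-4-one | COc1cc(OC)c(OC)cc1CC1=CO[C@@H](c2cc(OC)c(OC)c(OC)c2)C(=[N+]=[N-])C1=O | intermediate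
13 | (S)-3-(oxomethylidene)-4-(2,4,5-trimethoxybenzyl)-2-(3,4,5-trimethoxyphenyl)-2,3-dihydrofuran (ketene) | COc1cc(OC)c(OC)cc1CC1=CO[C@@H](c2cc(OC)c(OC)c(OC)c2)C1=C=O | intermediate
14 | (S)-methoxy[4-(2,4,5-trimethoxybenzyl)-2-(3,4,5-trimethoxyphenyl)furan-3(2H)-ylidene]methanol (ester enol, alkene geometry not defined) | COc1cc(OC)c(OC)cc1CC1=CO[C@@H](c2cc(OC)c(OC)c(OC)c2)C1=C(O)OC | intermediate
15 | methyl (2R,3S)-4-(2,4,5-trimethoxybenzyl)-2-(3,4,5-trimethoxyphenyl)-2,3-dihydrofuran-3-carboxylate (2,3-cis) | COc1cc(OC)c(OC)cc1CC1=CO[C@@H](c2cc(OC)c(OC)c(OC)c2)[C@H]1C(=O)OC | intermediate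
16 | methyl (2R,3S,4R)-4-(2,4,5-trimethoxybenzyl)-2-(3,4,5-trimethoxyphenyl)tetrahydrofuran-3-carboxylate (all-cis) | COc1cc(OC)c(OC)cc1C[C@H]1CO[C@@H](c2cc(OC)c(OC)c(OC)c2)[C@H]1C(=O)OC | intermediate
17 | [(2R,3R,4R)-4-(2,4,5-trimethoxybenzyl)-2-(3,4,5-trimethoxyphenyl)tetrahydrofuran-3-yl]methanol (all-cis) | COc1cc(OC)c(OC)cc1C[C@H]1CO[C@@H](c2cc(OC)c(OC)c(OC)c2)[C@H]1CO | target

## Step count and risks

Total: 9 steps. Longest linear sequence: 7 steps (steps 1, 2, 5, 6, 7, 8, 9 from aldehyde 1; equally steps 3 to 9 from aldehyde 6).

**Step 7 (key step).** The most likely failure is loss of control at C3: protonation of enol 14 on the wrong face or at C5, or later epimerisation of the acidic C3–H, each of which erodes the 2,3-cis relationship. A lesser concern is diversion of the excited diazoketone into a 1,2-hydride shift from C2–H. The fallback changes the way C3 is set. It sets out from 15, whatever its composition at C3. DBU (CH2Cl2, 25 °C) isomerises it through the dienolate into the conjugated ester methyl (S)-4-(2,4,5-trimethoxybenzyl)-2-(3,4,5-trimethoxyphenyl)-2,5-dihydrofuran-3-carboxylate F1. Hydrogenation of the tetrasubstituted C3=C4 bond (H2, 50 bar, Rh/Al2O3, EtOAc) from the face opposite ring A then sets C3 and C4 together by syn addition and comes back to the route at 16.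

**Step 6.** The most likely failure is ring opening of the lithium enolate by β-elimination of O1, a vinylogous carboxylate leaving group. This would racemise C2 on reclosure or leave an open-chain dienone. The fallback avoids a persistent enolate. It sets out from 10, which is condensed with tert-butoxybis(dimethylamino)methane (toluene, 70 °C) to the enaminone (S)-3-[(dimethylamino)methylidene]-5-(2,4,5-trimethoxybenzyl)-2-(3,4,5-trimethoxyphenyl)-2,3-dihydro-4H-pyran-4-one F2. Diazo transfer to F2 with 4-toluenesulfonyl azide (CH2Cl2, 25 °C) expels the formamidine and comes back to the route at 12.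

**Step 5.** The most likely failure is decomposition of the very electron-rich benzylic chloride 8 and Wurtz-type homocoupling during zinc insertion, so that too little 9 reaches the coupling. The fallback avoids any benzylic halide or benzylic metal and makes steps 3 and 4 unnecessary. It sets out from 5 and aldehyde 6, which are joined by a Nozaki–Hiyama–Kishi reaction (CrCl2, NiCl2 cat., DMF, 25 °C) to the carbinol (2R)-5-[hydroxy(2,4,5-trimethoxyphenyl)methyl]-2-(3,4,5-trimethoxyphenyl)-2,3-dihydro-4H-pyran-4-one F3, a mixture at the carbinol carbon. Ionic deoxygenation of this doubly activated alcohol (Et3SiH, CF3CO2H, CH2Cl2, −20 °C), with hydride expected at the benzylic carbon so that the vinylogous ester is restored, comes back to the route at 10.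

**Step 8.** The most likely failure is migration of the double bond on the metal surface into conjugation with the ester, or epimerisation at C3 before the alkene is reduced; cleavage of the benzylic C2–O1 bond is a further risk. The fallback reverses the order of the last two operations. It sets out from 15, whose ester is reduced first with iBu2AlH (CH2Cl2, −78 °C) to [(2R,3R)-4-(2,4,5-trimethoxybenzyl)-2-(3,4,5-trimethoxyphenyl)-2,3-dihydrofuran-3-yl]methanol F4. In F4, C3 can no longer epimerise or draw the alkene into conjugation. Hydrogenation of F4 (H2, Rh/Al2O3, EtOAc, 25 °C) from the face opposite the two cis substituents comes back to the route at 17.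

## Further compounds

F1 | step 7 | methyl (S)-4-(2,4,5-trimethoxybenzyl)-2-(3,4,5-trimethoxyphenyl)-2,5-dihydrofuran-3-carboxylate | COc1cc(OC)c(OC)cc1CC1=C(C(=O)OC)[C@H](c2cc(OC)c(OC)c(OC)c2)OC1
F2 | step 6 | (S)-3-[(dimethylamino)methylidene]-5-(2,4,5-trimethoxybenzyl)-2-(3,4,5-trimethoxyphenyl)-2,3-dihydro-4H-pyran-4-one | COc1cc(OC)c(OC)cc1CC1=CO[C@@H](c2cc(OC)c(OC)c(OC)c2)C(=CN(C)C)C1=O
F3 | step 5 | (2R)-5-[hydroxy(2,4,5-trimethoxyphenyl)methyl]-2-(3,4,5-trimethoxyphenyl)-2,3-dihydro-4H-pyran-4-one | COc1cc(OC)c(OC)cc1C(O)C1=CO[C@@H](c2cc(OC)c(OC)c(OC)c2)CC1=O
F4 | step 8 | [(2R,3R)-4-(2,4,5-trimethoxybenzyl)-2-(3,4,5-trimethoxyphenyl)-2,3-dihydrofuran-3-yl]methanol | COc1cc(OC)c(OC)cc1CC1=CO[C@@H](c2cc(OC)c(OC)c(OC)c2)[C@H]1CO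
A1 | alternative 1 | (4S,5R)-4-(3,4,5-trimethoxyphenyl)-5-[(Z)-3-(2,4,5-trimethoxyphenyl)prop-1-en-1-yl]-1,3-dioxolane | COc1cc(cc(OC)c1OC)[C@@H]1OCO[C@@H]1/C=C\Cc1cc(OC)c(OC)cc1OC
A2 | alternative 1 | (2R,3S,4R)-4-(2,4,5-trimethoxybenzyl)-2-(3,4,5-trimethoxyphenyl)tetrahydrofuran-3-carbaldehyde | COc1cc(OC)c(OC)cc1C[C@H]1CO[C@@H](c2cc(OC)c(OC)c(OC)c2)[C@H]1C=O
A3 | alternative 2 | (S)-2-[(tert-butyldimethylsilyloxy)methyl]-1-(3,4,5-trimethoxyphenyl)buta-2,3-dien-1-ol | C=C=C(CO[Si](C)(C)C(C)(C)C)[C@@H](O)c1cc(OC)c(OC)c(OC)c1
A4 | alternative 2 | (S)-3-(tert-butyldimethylsilyloxymethyl)-4-(2,4,5-trimethoxybenzyl)-2-(3,4,5-trimethoxyphenyl)-2,5-dihydrofuran | COc1cc(OC)c(OC)cc1CC1=C(CO[Si](C)(C)C(C)(C)C)[C@H](c2cc(OC)c(OC)c(OC)c2)OC1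
A5 | alternative 3 | diethyl 2-(3,4,5-trimethoxybenzylidene)malonate | CCOC(=O)C(=Cc1cc(OC)c(OC)c(OC)c1)C(=O)OCC
A6 | alternative 3 | 1-iodo-2,4,5-trimethoxybenzene | COc1cc(OC)c(I)cc1OC
A7 | alternative 3 | prop-2-yn-1-ol | C#CCO
A8 | alternative 3 | diethyl (S,Z)-4-(2,4,5-trimethoxybenzylidene)-2-(3,4,5-trimethoxyphenyl)dihydrofuran-3,3(2H)-dicarboxylate | CCOC(=O)C1(C(=O)OCC)[C@H](c2cc(OC)c(OC)c(OC)c2)OC/C1=C\c1cc(OC)c(OC)cc1OC
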